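Remark: ring B positions are called by the chromone numbering of the target (O1, C2 to C8a) in every intermediate; Ar = 7-methoxy-4-oxo-2-(2-phenylethyl)-4H-chromen-6-yl, TBS = tert-butyldimethylsilyl; diol 8 is assumed to be the commercial (1S,2S) product of the microbial cis-dihydroxylation of bromobenzene.

## Analysis of the target

The target is an ether-linked pair of 2-(2-phenylethyl)chromones. Unit A is a fully aromatic 7-methoxychromone bound through its C6 oxygen. Unit B is a 5,6,7,8-tetrahydrochromone whose carbocycle (ring B: C4a, C5, C6, C7, C8, C8a) carries hydroxyls on C5, C6 and C7 and the aryloxy group on C8. The four contiguous stereocentres are 5S,6R,7S,8S: the oxygens on C5, C7 and C8 lie on one face of ring B and the C6 oxygen on the other, so C7/C8 are cis, C6/C7 trans and C5/C6 trans. Ring B is a dihydroarene polyol: loss of water or of the phenol from C5 or C8 (both allylic to the pyranone enol ether C4a=C8a) aromatises it under acid or base, and the 4-pyranones are opened by hard nucleophiles. As long as C8a is still a ketone, C8 is an α-aryloxy carbon with a β-oxygen on C7, so it can epimerise and eliminate. The hard parts are the hindered secondary alkyl aryl ether that joins two elaborate halves with defined configuration, and four consecutive oxygenated centres with mixed relationships in a ring that aromatises easily. The strategy rests on one feature: O1 on C8a and the hydroxyl oxygen on C6 are 1,4-related across C4a–C5, and the C6 oxygen is anti to the cis pair on C7 and C8. That is the pattern left by a two-oxygen bridge laid across C8a and C6 of a 1-bromocyclohexa-1,3-diene that already holds the cis C7 and C8 oxygens.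

## Retrosynthetic reasoning

**20 from 19.** The last disconnection removes the two silyl groups from O6 and O7. The free triol is the most fragile compound of the route, so it is unveiled last, under buffered, non-basic fluoride conditions.

**19 from 17.** The O1–C2 bond of pyranone B and the C5–O bond are cut together. In 17, C5 is the β-carbon of an alkene activated by two carbonyl groups, and the C8a ketone lies next to an ynone. Formal addition of the elements of water at C5 releases the C8a enol, whose oxygen can close onto the alkyne. The forward step must put the C5 oxygen anti to the C6 silyloxy group and must close the ring through the C8a oxygen, not the new C5 hydroxyl.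

**17 from 15 and 16.** Both bonds to the C4 carbonyl (C4a–C4 and C4–C3) are cut in a carbonylative alkynylation. This brings in C2, C3 and the phenylethyl chain as the terminal alkyne 16 and uses the enone carbon C4a as the site of coupling, so no regioselective enolate chemistry next to C8 is needed.

**15 from 14 from 13.** The C4a–I bond comes from α-iodination of the enone, and the O6 silyl group from silylation of 13. The C6 hydroxyl has to be capped first, because a free γ-hydroxyl would trap the acylpalladium intermediate as a lactone and would compete as a nucleophile in the pyranone closure.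

**13 from 10 (key disconnection).** The C8a–O and C6–O bonds are cut together. A photooxygenation of the bromodiene 10 delivers both oxygens in one [4+2] event on the face opposite the C7 and C8 substituents. Reduction of the peroxide and loss of bromide from C8a then give the C8a ketone (the future O1) and the C6 alcohol, with C4a=C5 left as an enone ready for the two later bond formations. Cutting here, and not at the C7 or C8 oxygens, leaves the cis C7/C8 pair to come with absolute control from the starting diol.

**10 from 9 and 7.** The aryl C–O bond is cut, not the C8–O bond. The C8–O bond already exists with the right configuration in 9. Making it by substitution would need inversion from a trans precursor and would invite aromatisation of the dienol. An oxidative aryl transfer to the hydroxyl keeps C8 untouched. The coupling is placed early, on the simplest alcohol of the route.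

**9 from 8; 7 from 5, 2, 3 and 1.** The O7 silyl ether comes from regioselective silylation of 8 at the hydroxyl remote from bromine. The aryl donor 7 comes from bromochromone 5 by borylation. The pyranone of 5 is cut at O1–C2 and C2–C3 into the acetophenone 2 and the ester 3. The bromine of 2 marks the later ether position and is introduced on paeonol 1, where the directing effects are unambiguous.

## Alternatives that were turned down

**Alternative 1:** Ring B is cut at C5–C6 and C7–C8, a [4+2] between a pyranone-based dienol and a symmetrical dienophile.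
- Forward key step: irradiation of the formyl pyranone A1 with a chiral titanium diolate shifts a hydrogen from the ether methylene to the excited formyl group. The transient dienol A2 is trapped by the enedione A3 to give A4, closing ring B and setting all four stereocentres at once.
- For: this is more convergent than the chosen route, needs no fermentation-derived material, and fixes the C5 oxygen firmly, which is the least secure centre of the chosen route.
- Against: photoenolisation–cycloaddition is established for ortho-alkyl aryl carbonyl compounds, not for a 4-pyranone, whose own photochemistry competes. The two acetyl groups of A4 must then become hydroxyls by twofold Baeyer–Villiger oxidation. Each acetyl is α-epimerisable and β to an oxygen leaving group (C5 ether, C8 hydroxyl), so elimination toward the aromatic chromone and retro-aldol cleavage at C7–C8 threaten. The aryl ether would still have to be made, late, on a crowded secondary alcohol of a precious intermediate.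
- Comparison: the chosen route forms the ether first on a simple alcohol, needs no carbon-to-oxygen corrections, and sets C6, C7 and C8 by precedented, substrate-controlled events.

**Alternative 2:** Both pyranones are cut at C2–C3.
- Forward key step: the polyanion of the bis-methyl ketone A5, made with excess lithium amide base, is acylated at both methyl carbons by the amide A6 to give the bis-1,3-diketone A7; twofold cyclodehydration would follow.
- For: it uses the latent symmetry of the two phenylethylpyranone units, avoids palladium carbonylation and the reactive acyl enone 17, and is at least as economical as the chosen route for the pyranone parts.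
- Against: A5 already contains all four stereocentres and the aryl ether, so the stereochemical problem is only moved into an unspecified synthesis of a fully oxygenated acylcyclohexanedione. The polyanion sits next to a C5 silyloxy group and an acidic C8 hydrogen, so elimination and epimerisation are likely. The acid needed for double cyclodehydration would ionise the C5 oxygen and strip the silyl ethers.
- Comparison: the chosen route closes pyranone B at the ynone oxidation level under near-neutral conditions, after C6 to C8 are secure.

**Alternative 3:** Unit B is cut at C4a–C5 and O1–C2, back to the open-chain triketo aldehyde A8, whose C6–C8 triad comes from the carbohydrate pool.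
- Forward key step: under secondary ammonium carboxylate catalysis the doubly activated C4a adds to the C5 aldehyde (6-exo aldol closure of ring B). The C8a enol oxygen then condenses with the C2 ketone to give A9, which is identical with compound 19 of the chosen route.
- For: both rings of unit B form in one flask, O1 is present from the start, and neither photochemistry nor palladium is needed; on these points it is stronger.
- Against: C5 is set in a reversible aldol with little bias, no better than the hydration of the chosen route. The aldol of a doubly activated methylene under these conditions normally goes on to dehydrate, which here means irreversible aromatisation. The open-chain α-aryloxy triketone is configurationally labile at C8, and the β-silyloxy aldehyde eliminates easily. Building A8 with its aryl ether needs a long, protecting-group-heavy sequence.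
- Comparison: the chosen route keeps all intermediates cyclic, where C8 is better held, and reaches 19 in eight steps from diol 8.

Key step: step 6

## Route

Step 1
Reactants: 1 paeonol (1-(2-hydroxy-4-methoxyphenyl)ethan-1-one)
Product: 2 bromopaeonol 1-(5-bromo-2-hydroxy-4-methoxyphenyl)ethan-1-one
Conditions: NBS (1.05 equiv), MeCN, 0 °C → rt
Reagents that add atoms: N-bromosuccinimide, O=C1CCC(=O)N1Br
Why: Electrophilic aromatic bromination; C5' is para to the phenol and ortho to the methoxy group and is the most activated open position, while the position between the two oxygens is crowded and the one next to the acetyl group is not activated.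

Step 2
Reactants: 2 bromopaeonol; 3 ethyl 3-phenylpropanoate
Product: 5 bromochromone 6-bromo-7-methoxy-2-(2-phenylethyl)-4H-chromen-4-one, via 1,3-diketone 4 (not isolated)
Conditions: NaH (4 equiv), THF, 65 °C; then conc. HCl, AcOH, 90 °C
Reagents that add atoms: none
Why: Crossed Claisen condensation of the phenoxide/enolate dianion of 2 with ester 3 gives the chelated 1,3-diketone 4, and acid-catalysed cyclodehydration (phenol onto the distal ketone, loss of water) closes the pyranone; this is the standard construction of 2-(2-phenylethyl)chromones and the aryl bromide is inert to it.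

Step 3
Reactants: 5 bromochromone
Product: 7 potassium trifluoro[7-methoxy-4-oxo-2-(2-phenylethyl)-4H-chromen-6-yl]borate, via pinacol boronate 6 (not isolated)
Conditions: B2pin2 (1.2 equiv), PdCl2(dppf) (3 mol %), KOAc (3 equiv), 1,4-dioxane, 85 °C; then KHF2 (aq., 4 equiv), MeOH, rt
Reagents that add atoms: bis(pinacolato)diboron, CC1(C)OB(OC1(C)C)B1OC(C)(C)C(C)(C)O1; potassium hydrogen difluoride, [K+].[F-].F
Why: Miyaura borylation (oxidative addition of the aryl bromide to zerovalent palladium, acetate-assisted boryl transfer) followed by fluoride exchange gives a monomeric, air-stable aryltrifluoroborate, the aryl donor best suited to copper-mediated etherification of aliphatic alcohols; the chromone enone is not affected.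

Step 4
Reactants: 8 (1S,2S)-3-bromocyclohexa-3,5-diene-1,2-diol
Product: 9 silyl ether (1S,6S)-2-bromo-6-[(tert-butyldimethylsilyl)oxy]cyclohexa-2,4-dien-1-ol
Conditions: TBSCl (1.05 equiv), imidazole (2.2 equiv), DMF, −20 °C
Reagents that add atoms: tert-butyldimethylsilyl chloride, CC(C)(C)[Si](C)(C)Cl
Why: Regioselective monosilylation, known for halodiene cis-diols: the hydroxyl next to the C–Br carbon is more hindered and less nucleophilic (inductive effect of the vinyl bromide), so the bulky silyl chloride should take the remote hydroxyl (the future O7) at low temperature; no stereocentre is touched.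

Step 5
Reactants: 9 silyl ether; 7 aryltrifluoroborate (2 equiv)
Product: 10 bromodiene aryl ether (5S,6S)-6-(ArO)-1-bromo-5-(TBSO)cyclohexa-1,3-diene
Conditions: Cu(OAc)2·H2O (20 mol %), DMAP (40 mol %), 4 Å MS, O2 (1 atm), CH2Cl2, rt
Reagents that add atoms: none
Why: Chan–Lam oxidative etherification (aryl transfer from boron to divalent copper, coordination of the alcohol, oxidation to trivalent copper, C–O reductive elimination); the bond formed is aryl C–O, the C8–O bond is never broken, so C8 keeps its configuration cis to the C7 silyloxy group. The near-neutral conditions at room temperature avoid alkoxide formation and with it silyl migration, dehydration and cyclodimerisation of the dienol.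

Step 6
Reactants: 10 bromodiene aryl ether
Product: 13 hydroxy enone (4R,5S,6S)-6-(ArO)-5-(TBSO)-4-hydroxycyclohex-2-en-1-one, via bromo endoperoxide 11 (not isolated), via gem-bromohydrin 12 (not isolated)
Conditions: O2, rose bengal (2 mol %), visible light, CH2Cl2–MeOH 9:1, −40 °C; then thiourea (1.5 equiv), MeOH, −40 °C → rt
Reagents that add atoms: dioxygen, O=O
Why: Singlet oxygen, formed by energy transfer from excited rose bengal, adds suprafacially to the diene termini C8a and C6 in a concerted [4+2] cycloaddition and gives the bicyclic peroxide 11. The closest known reaction type is the photooxygenation of protected halocyclohexadiene cis-diols followed by thiourea reduction to 4-hydroxycyclohex-2-enones. Thiourea cleaves the O–O bond by attack at oxygen, and the gem-bromohydrin 12 at C8a expels bromide to give the C8a ketone conjugated with C4a=C5. No ring of the target is closed: the dioxabicyclo[2.2.2]octene bridge of 11 is formed by the cycloaddition and opened again by the reduction, and serves only to deliver both oxygens to one face. The one new stereocentre that survives, C6, is set by the face of attack: the C7 silyloxy and C8 aryloxy groups stand on the same side and flank both diene termini, so oxygen should enter from the opposite face and give 6R, anti to O7; the C8a centre of 11 and 12 disappears with the ketone. Facial selectivity is further helped by the absence of a free hydroxyl that could steer oxygen syn by hydrogen bonding. Periselectivity ([4+2] over ene reaction) is secured by the locked s-cis diene, and the position of the carbonyl (C8a, not C6) by the bromine, provided that no base is present before the reduction to trigger a Kornblum–DeLaMare fragmentation. The chromone, the aryl ether and the phenylethyl groups should be inert to singlet oxygen at this temperature.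

Step 7
Reactants: 13 hydroxy enone
Product: 14 bis-silyl enone (4R,5R,6S)-6-(ArO)-4,5-bis(TBSO)cyclohex-2-en-1-one
Conditions: TBSOTf (1.3 equiv), 2,6-lutidine (2.5 equiv), CH2Cl2, −78 °C
Reagents that add atoms: tert-butyldimethylsilyl trifluoromethanesulfonate, CC(C)(C)[Si](C)(C)OS(=O)(=O)C(F)(F)F
Why: Silylation of the C6 hydroxyl with a silyl triflate and a hindered pyridine base, fast at low temperature and mild enough for the base-sensitive α-aryloxy ketone; a free γ-hydroxyl would otherwise trap the acylpalladium intermediate of step 9 as a butenolide and compete as a nucleophile in step 10, and the bulky ether also shields the upper face of C5.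

Step 8
Reactants: 14 bis-silyl enone
Product: 15 iodoenone (4R,5R,6S)-6-(ArO)-4,5-bis(TBSO)-2-iodocyclohex-2-en-1-one
Conditions: I2 (2 equiv), pyridine–CH2Cl2 1:1, 0 °C → rt
Reagents that add atoms: iodine, II
Why: α-Iodination of an enone with iodine and pyridine (conjugate addition of pyridine at C5, iodination of the enolate at C4a, elimination of pyridine, a Baylis–Hillman-type sequence); it is well established for 4-silyloxycyclohexenones and places the halogen only at C4a.

Step 9
Reactants: 15 iodoenone; 16 4-phenylbut-1-yne
Product: 17 ynone (4R,5R,6S)-6-(ArO)-4,5-bis(TBSO)-2-(5-phenylpent-2-ynoyl)cyclohex-2-en-1-one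
Conditions: CO (1 atm), PdCl2(PPh3)2 (5 mol %), Et3N (2 equiv), THF, rt; filtered through a short silica pad and used at once
Reagents that add atoms: carbon monoxide, [C-]#[O+]
Why: Carbonylative Sonogashira coupling of a vinyl iodide: oxidative addition of the C4a–I bond to zerovalent palladium, CO insertion to the acylpalladium species, amine-assisted alkynyl transfer and reductive elimination give the ynone; copper-free conditions under a CO atmosphere are chosen to disfavour direct alkynylation.

Step 10
Reactants: 17 ynone
Product: 19 bis-silyl ether (5S,6R,7R,8S)-8-(ArO)-6,7-bis(TBSO)-5-hydroxy-2-(2-phenylethyl)-5,6,7,8-tetrahydro-4H-chromen-4-one, via hydroxy diketone enol 18 (not isolated)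
Conditions: H2O (20 equiv), Et3N (0.3 equiv), THF, 0 °C → rt
Reagents that add atoms: water, O
Why: Proposed new method: C5 of 17 is the β-carbon of an alkylidene 1,3-dicarbonyl unit, so water should add there reversibly (oxa-Michael addition; closest known type: hydration and alcohol addition to alkylidene β-dicarbonyl compounds and base-catalysed hydration of enones); the adduct enolises toward C8a to give 18, whose enol oxygen closes 6-endo-dig onto the ynone (closest known type: cyclisation of 2-hydroxyaryl ynones and alkynyl 1,3-diketones to chromones and 4-pyranones). Once the pyranone exists the C4a=C5 acceptor is gone and the C5 hydroxyl can no longer be lost. Water should enter anti to the C6 silyloxy group and give 5S, and because the addition is reversible the trans C5/C6 arrangement is also expected to be drained preferentially into product.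

Step 11
Reactants: 19 bis-silyl ether
Product: 20 target (5S,6R,7S,8S)-8-(ArO)-5,6,7-trihydroxy-2-(2-phenylethyl)-5,6,7,8-tetrahydro-4H-chromen-4-one
Conditions: HF·pyridine, pyridine, THF, 0 °C → rt
Reagents that add atoms: none
Why: Fluoride-mediated cleavage of the two secondary silyl ethers; the buffered, mildly acidic and non-basic medium avoids β-elimination and aromatisation of the triol and ring opening of the pyranones, and no stereocentre is touched.

## Compound list

1 | paeonol, 1-(2-hydroxy-4-methoxyphenyl)ethan-1-one | COc1ccc(C(C)=O)c(O)c1 | starting material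
2 | 1-(5-bromo-2-hydroxy-4-methoxyphenyl)ethan-1-one | CC(=O)c1cc(Br)c(OC)cc1O | intermediate
3 | ethyl 3-phenylpropanoate | CCOC(=O)CCc1ccccc1 | starting material
4 | 1-(5-bromo-2-hydroxy-4-methoxyphenyl)-5-phenylpentane-1,3-dione | COc1cc(O)c(cc1Br)C(=O)CC(=O)CCc1ccccc1 | intermediate (not isolated)
5 | 6-bromo-7-methoxy-2-(2-phenylethyl)-4H-chromen-4-one | COc1cc2oc(CCc3ccccc3)cc(=O)c2cc1Br | intermediate
6 | 7-methoxy-2-(2-phenylethyl)-6-(4,4,5,5-tetramethyl-1,3,2-dioxaborolan-2-yl)-4H-chromen-4-one | COc1cc2oc(CCc3ccccc3)cc(=O)c2cc1B1OC(C)(C)C(C)(C)O1 | intermediate (not isolated)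
7 | potassium trifluoro[7-methoxy-4-oxo-2-(2-phenylethyl)-4H-chromen-6-yl]borate | COc1cc2oc(CCc3ccccc3)cc(=O)c2cc1[B-](F)(F)F.[K+] | intermediate
8 | (1S,2S)-3-bromocyclohexa-3,5-diene-1,2-diol | O[C@H]1C=CC=C(Br)[C@H]1O | starting material
9 | (1S,6S)-2-bromo-6-[(tert-butyldimethylsilyl)oxy]cyclohexa-2,4-dien-1-ol | CC(C)(C)[Si](C)(C)O[C@H]1C=CC=C(Br)[C@H]1O | intermediate
10 | 6-{[(1S,6S)-2-bromo-6-[(tert-butyldimethylsilyl)oxy]cyclohexa-2,4-dien-1-yl]oxy}-7-methoxy-2-(2-phenylethyl)-4H-chromen-4-one | CC(C)(C)[Si](C)(C)O[C@H]1C=CC=C(Br)[C@H]1Oc1cc2c(=O)cc(CCc3ccccc3)oc2cc1OC | intermediate (precursor of the key step)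
11 | 1-bromo-7-(ArO)-8-(TBSO)-2,3-dioxabicyclo[2.2.2]oct-5-ene, peroxide bridge anti to both oxygen substituents | COc1cc2oc(CCc3ccccc3)cc(=O)c2cc1O[C@@H]1[C@]3(Br)C=C[C@@H](OO3)[C@@H]1O[Si](C)(C)C(C)(C)C | intermediate (not isolated)
12 | 1-bromo-6-(ArO)-5-(TBSO)cyclohex-2-ene-1,4-diol, both hydroxyls anti to the ArO and TBSO groups | COc1cc2oc(CCc3ccccc3)cc(=O)c2cc1O[C@@H]1[C@](O)(Br)C=C[C@@H](O)[C@@H]1O[Si](C)(C)C(C)(C)C | intermediate (not isolated)
13 | (4R,5S,6S)-6-(ArO)-5-[(tert-butyldimethylsilyl)oxy]-4-hydroxycyclohex-2-en-1-one | COc1cc2oc(CCc3ccccc3)cc(=O)c2cc1O[C@@H]1C(=O)C=C[C@@H](O)[C@@H]1O[Si](C)(C)C(C)(C)C | intermediate (product of the key step)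
14 | (4R,5R,6S)-6-(ArO)-4,5-bis[(tert-butyldimethylsilyl)oxy]cyclohex-2-en-1-one | COc1cc2oc(CCc3ccccc3)cc(=O)c2cc1O[C@@H]1C(=O)C=C[C@@H](O[Si](C)(C)C(C)(C)C)[C@@H]1O[Si](C)(C)C(C)(C)C | intermediate
15 | (4R,5R,6S)-6-(ArO)-4,5-bis[(tert-butyldimethylsilyl)oxy]-2-iodocyclohex-2-en-1-one | COc1cc2oc(CCc3ccccc3)cc(=O)c2cc1O[C@@H]1C(=O)C(I)=C[C@@H](O[Si](C)(C)C(C)(C)C)[C@@H]1O[Si](C)(C)C(C)(C)C | intermediate
16 | 4-phenylbut-1-yne | C#CCCc1ccccc1 | starting material
17 | (4R,5R,6S)-6-(ArO)-4,5-bis[(tert-butyldimethylsilyl)oxy]-2-(5-phenylpent-2-ynoyl)cyclohex-2-en-1-one | COc1cc2oc(CCc3ccccc3)cc(=O)c2cc1O[C@@H]1C(=O)C(C(=O)C#CCCc2ccccc2)=C[C@@H](O[Si](C)(C)C(C)(C)C)[C@@H]1O[Si](C)(C)C(C)(C)C | intermediate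
18 | C5 water adduct of 17 as its C8a enol: 6-(ArO)-4,5-bis(TBSO)-3-hydroxy-2-(5-phenylpent-2-ynoyl)cyclohex-1-en-1-ol, C5 hydroxyl anti to the C6 silyloxy group | COc1cc2oc(CCc3ccccc3)cc(=O)c2cc1O[C@@H]1C(O)=C(C(=O)C#CCCc2ccccc2)[C@H](O)[C@@H](O[Si](C)(C)C(C)(C)C)[C@@H]1O[Si](C)(C)C(C)(C)C | intermediate (not isolated)
19 | (5S,6R,7R,8S)-8-(ArO)-6,7-bis[(tert-butyldimethylsilyl)oxy]-5-hydroxy-2-(2-phenylethyl)-5,6,7,8-tetrahydro-4H-chromen-4-one | COc1cc2oc(CCc3ccccc3)cc(=O)c2cc1O[C@@H]1c2oc(CCc3ccccc3)cc(=O)c2[C@H](O)[C@@H](O[Si](C)(C)C(C)(C)C)[C@@H]1O[Si](C)(C)C(C)(C)C | intermediate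
20 | (5S,6R,7S,8S)-5,6,7-trihydroxy-8-{[7-methoxy-4-oxo-2-(2-phenylethyl)-4H-chromen-6-yl]oxy}-2-(2-phenylethyl)-5,6,7,8-tetrahydro-4H-chromen-4-one | COc1cc2oc(CCc3ccccc3)cc(=O)c2cc1O[C@@H]1c2oc(CCc3ccccc3)cc(=O)c2[C@H](O)[C@@H](O)[C@@H]1O | target

## Step count and least certain steps

Total: 11 steps. Longest linear sequence: 10 steps (from 1 through steps 1 to 3 and 5 to 11); the branch from diol 8 is 8 steps (steps 4 to 11).

**Step 10 (proposed new method).** Three processes may spoil it. The ring closure may go through the new C5 hydroxyl instead of the C8a enol oxygen. The water addition may reverse, or occur with poor facial selectivity at C5, because the axial C7 silyloxy group partly shields the face that the C6 group leaves open. The amine may enolise the acyl enone toward C8 and start β-elimination and aromatisation. The fallback uses only established reactions; it sets out from 14 and comes back to the route at 20. Copper-catalysed conjugate borylation of 14 (CuCl, NaOtBu, bis[2-(diphenylphosphino)phenyl] ether, B2pin2, MeOH, THF, rt) should place boron on C5 anti to the C6 silyloxy group and give the β-boryl ketone F1. NaBO3·4H2O in THF–H2O oxidises it with retention, without isolation, to the β-hydroxy ketone F2, a formal hydration that is irreversible and kinetically controlled. Silylation (TBSOTf, 2,6-lutidine, −78 °C) gives the tris-silyl ketone F3. Its dibutylboron enolate, formed on the methylene side C4a (Bu2BOTf, iPr2NEt, CH2Cl2, −78 °C), is added to 5-phenylpent-2-ynal F4 (from 16 by lithiation with n-BuLi and formylation with DMF). This gives the aldol F5 as a mixture at the two new centres, both of which vanish on oxidation with Dess–Martin periodinane to the alkynyl 1,3-diketone F6. The enol of F6 has a single free oxygen nucleophile and should close 6-endo-dig with K2CO3 in acetone to the pyranone F7, the 5,6,7-tris-silyl ether of the target. HF·pyridine as in step 11 then gives 20.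

**Step 6 (key step).** Facial discrimination may be incomplete, because the two shielding groups are conformationally mobile ethers and not a rigid acetal. Ene hydroperoxidation may compete, and the peroxide may fragment toward the C6 ketone if it meets base or warms before reduction. The fallback sets out from 10 and comes back at 13. mCPBA buffered with NaHCO3 in CH2Cl2 at 0 °C should epoxidise the unhalogenated, more electron-rich C5=C6 bond anti to the C7 silyloxy group and give the vinyl epoxide F8. Sodium phenylselenide (PhSeSePh, NaBH4, EtOH, 0 °C) opens it at the allylic carbon C5 with inversion to the hydroxy selenide F9, in which the C6 oxygen already has its final configuration. Oxidation at selenium (H2O2, pyridine, THF, −40 °C → rt) sets off a [2,3]-sigmatropic shift that moves the oxygen from selenium to C8a and the double bond to C4a=C5. C8a then carries bromine and oxygen and collapses to the ketone with loss of the selenium residue and of bromide, which gives 13.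

**Step 5.** Aryl transfer and C–O reductive elimination may be slow at a hindered secondary allylic alcohol with an ortho-substituted aryl group. The borate may meanwhile be consumed by protodeboronation and phenol formation, and the dienol may dehydrate to an arene or cyclodimerise on long standing. The fallback sets out from 5 and 9 and comes back at 10. Halogen exchange on 5 (NaI, CuI, trans-N,N'-dimethylcyclohexane-1,2-diamine, 1,4-dioxane, 110 °C) gives the aryl iodide F10. An Ullmann-type etherification of 9 with F10 (CuI, 3,4,7,8-tetramethyl-1,10-phenanthroline, Cs2CO3, toluene, 80 °C) forms the same aryl C–O bond through an aryl electrophile, again without touching C8. The price is heat and carbonate base, under which silyl migration from O7 to O8 has to be watched.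

**Step 9.** Alkynyl transfer may outrun CO insertion and give direct alkynylation, and the amine may degrade the electrophilic product. The fallback sets out from 15 and 16 and comes back at 17. A Nozaki–Hiyama–Kishi coupling of 15 with 5-phenylpent-2-ynal F4 (CrCl2, NiCl2 cat., DMF, rt) gives the carbinol F11 as both epimers. Dess–Martin periodinane (NaHCO3, CH2Cl2, 0 °C) oxidises it to 17 without CO or amine base.

## Further compounds

F1 | step 10 | β-boryl ketone: 6-(ArO)-4,5-bis(TBSO)-3-(4,4,5,5-tetramethyl-1,3,2-dioxaborolan-2-yl)cyclohexan-1-one, boron anti to the C6 silyloxy group | COc1cc2oc(CCc3ccccc3)cc(=O)c2cc1O[C@@H]1C(=O)C[C@H](B2OC(C)(C)C(C)(C)O2)[C@@H](O[Si](C)(C)C(C)(C)C)[C@@H]1O[Si](C)(C)C(C)(C)C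
F2 | step 10 | β-hydroxy ketone: 6-(ArO)-4,5-bis(TBSO)-3-hydroxycyclohexan-1-one, hydroxyl anti to the C6 silyloxy group | COc1cc2oc(CCc3ccccc3)cc(=O)c2cc1O[C@@H]1C(=O)C[C@H](O)[C@@H](O[Si](C)(C)C(C)(C)C)[C@@H]1O[Si](C)(C)C(C)(C)C
F3 | step 10 | tris-silyl ketone: 6-(ArO)-3,4,5-tris(TBSO)cyclohexan-1-one | COc1cc2oc(CCc3ccccc3)cc(=O)c2cc1O[C@@H]1C(=O)C[C@H](O[Si](C)(C)C(C)(C)C)[C@@H](O[Si](C)(C)C(C)(C)C)[C@@H]1O[Si](C)(C)C(C)(C)C
F4 | step 10 | 5-phenylpent-2-ynal | O=CC#CCCc1ccccc1
F5 | step 10 | aldol: 6-(ArO)-3,4,5-tris(TBSO)-2-(1-hydroxy-5-phenylpent-2-ynyl)cyclohexan-1-one, mixture at C2 and the carbinol carbon | COc1cc2oc(CCc3ccccc3)cc(=O)c2cc1O[C@@H]1C(=O)C(C(O)C#CCCc2ccccc2)[C@H](O[Si](C)(C)C(C)(C)C)[C@@H](O[Si](C)(C)C(C)(C)C)[C@@H]1O[Si](C)(C)C(C)(C)C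
F6 | step 10 | alkynyl 1,3-diketone as its enol: 6-(ArO)-3,4,5-tris(TBSO)-2-(5-phenylpent-2-ynoyl)cyclohex-1-en-1-ol | COc1cc2oc(CCc3ccccc3)cc(=O)c2cc1O[C@@H]1C(O)=C(C(=O)C#CCCc2ccccc2)[C@H](O[Si](C)(C)C(C)(C)C)[C@@H](O[Si](C)(C)C(C)(C)C)[C@@H]1O[Si](C)(C)C(C)(C)C
F7 | step 10 | 5,6,7-tris-O-TBS ether of the target | COc1cc2oc(CCc3ccccc3)cc(=O)c2cc1O[C@@H]1c2oc(CCc3ccccc3)cc(=O)c2[C@H](O[Si](C)(C)C(C)(C)C)[C@@H](O[Si](C)(C)C(C)(C)C)[C@@H]1O[Si](C)(C)C(C)(C)C
F8 | step 6 | vinyl epoxide: C5–C6 epoxide of 10, oxirane anti to the C7 silyloxy group | COc1cc2oc(CCc3ccccc3)cc(=O)c2cc1O[C@@H]1C(Br)=C[C@H]2O[C@H]2[C@@H]1O[Si](C)(C)C(C)(C)C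
F9 | step 6 | hydroxy selenide: 3-bromo-2-(ArO)-1-(TBSO)-5-(phenylselanyl)cyclohex-3-en-6-ol skeleton, selenium on C5 trans to the C6 hydroxyl | COc1cc2oc(CCc3ccccc3)cc(=O)c2cc1O[C@@H]1C(Br)=C[C@H]([Se]c2ccccc2)[C@@H](O)[C@@H]1O[Si](C)(C)C(C)(C)C
F10 | step 5 | 6-iodo-7-methoxy-2-(2-phenylethyl)-4H-chromen-4-one | COc1cc2oc(CCc3ccccc3)cc(=O)c2cc1I
F11 | step 9 | carbinol: 6-(ArO)-4,5-bis(TBSO)-2-(1-hydroxy-5-phenylpent-2-ynyl)cyclohex-2-en-1-one, both epimers at the carbinol carbon | COc1cc2oc(CCc3ccccc3)cc(=O)c2cc1O[C@@H]1C(=O)C(C(O)C#CCCc2ccccc2)=C[C@@H](O[Si](C)(C)C(C)(C)C)[C@@H]1O[Si](C)(C)C(C)(C)C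
A1 | alternative 1 | 3-[(4-methoxybenzyloxy)methyl]-4-oxo-6-(2-phenylethyl)-4H-pyran-2-carbaldehyde | O=Cc1oc(CCc2ccccc2)cc(=O)c1COCc1ccc(OC)cc1
A2 | alternative 1 | photodienol: 2-(hydroxymethylidene)-3-[(4-methoxybenzyloxy)methylidene]-6-(2-phenylethyl)-2,3-dihydro-4H-pyran-4-one | OC=C1OC(CCc2ccccc2)=CC(=O)C1=COCc1ccc(OC)cc1
A3 | alternative 1 | (E)-hex-3-ene-2,5-dione | CC(=O)/C=C/C(C)=O
A4 | alternative 1 | (5R,6S,7S,8S)-6,7-diacetyl-8-hydroxy-5-(4-methoxybenzyloxy)-2-(2-phenylethyl)-5,6,7,8-tetrahydro-4H-chromen-4-one | O[C@@H]1c2oc(CCc3ccccc3)cc(=O)c2[C@H](OCc2ccc(OC)cc2)[C@@H](C(C)=O)[C@@H]1C(C)=O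
A5 | alternative 2 | bis-methyl ketone core: 2-acetyl-6-(5-acetyl-4-hydroxy-2-methoxyphenoxy)-3,4,5-tris(TBSO)cyclohex-1-en-1-ol | CC(=O)c1cc(O[C@@H]2C(O)=C(C(C)=O)[C@H](O[Si](C)(C)C(C)(C)C)[C@@H](O[Si](C)(C)C(C)(C)C)[C@@H]2O[Si](C)(C)C(C)(C)C)c(OC)cc1O
A6 | alternative 2 | N-methoxy-N-methyl-3-phenylpropanamide | CON(C)C(=O)CCc1ccccc1
A7 | alternative 2 | bis-1,3-diketone | O=C(CC(=O)CCc1ccccc1)c1cc(O[C@@H]2C(O)=C(C(=O)CC(=O)CCc3ccccc3)[C@H](O[Si](C)(C)C(C)(C)C)[C@@H](O[Si](C)(C)C(C)(C)C)[C@@H]2O[Si](C)(C)C(C)(C)C)c(OC)cc1O
A8 | alternative 3 | triketo aldehyde: 4-(ArO)-2,3-bis(TBSO)-5,7,9-trioxo-11-phenylundecanal | O=C[C@@H](O[Si](C)(C)C(C)(C)C)[C@H](O[Si](C)(C)C(C)(C)C)[C@H](Oc1cc2c(=O)cc(CCc3ccccc3)oc2cc1OC)C(=O)CC(=O)CC(=O)CCc1ccccc1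
A9 | alternative 3 | 6,7-di-O-TBS ether of the target (identical with 19) | COc1cc2oc(CCc3ccccc3)cc(=O)c2cc1O[C@@H]1c2oc(CCc3ccccc3)cc(=O)c2[C@H](O)[C@@H](O[Si](C)(C)C(C)(C)C)[C@@H]1O[Si](C)(C)C(C)(C)C
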